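**Retrosynthetic overview**
- Feature: in ring B the ether carbon C1' sits between C2' (OH) and C6' (Br). C6'–Br is meta to the hydroxyl, so phenol bromination cannot place it; C1' is therefore treated as C2 of a 2-aryloxycyclohexane-1,3-dione whose two carbonyls become C2'–OH and C6'–Br.
- Endgame: target 16 from methyl ether 15 (BBr3); 15 from bromoenone 12 by halogenative aromatisation plus ortho/para bromination (C3', C5'); 12 from the symmetric dione 11 by deoxybromination.
- Key disconnection: ring B by [3+3] Michael–Claisen annulation of 4-aryloxyacetoacetate 6 with methyl acrylate 7 (bonds C3'–C4' and C1'–C6'), followed by decarboxylation.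
- Keto ester 6 from 3,5-dibromo-2-methoxyphenol 4 and methyl 4-chloroacetoacetate 5; phenol 4 from 3,5-dibromosalicylaldehyde 1 by O-methylation and Baeyer–Villiger (Dakin-type) oxidation.
- Ring order: ring A is bought complete; ring B is the only ring formed (step 4) and is aromatised in step 7.

Key step: step 4

Assumption: the 1,3-dicarbonyl compounds 8–11 are drawn as keto tautomers; they should exist largely as enols or enolates, their methine centres are configurationally labile, and no stereochemistry is specified. The target has no stereocentre.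

**Step 1**
Reactants: 1 3,5-dibromo-2-hydroxybenzaldehyde
Product: 2 3,5-dibromo-2-methoxybenzaldehyde
Conditions: MeI, K2CO3, DMF, rt to 40 °C
Reagents that add atoms: iodomethane, CI
Why: Williamson O-methylation of the acidic salicylaldehyde phenol; the aldehyde and aryl bromides are inert to K2CO3/MeI.

**Step 2**
Reactants: 2 3,5-dibromo-2-methoxybenzaldehyde
Product: 4 3,5-dibromo-2-methoxyphenol, via aryl formate 3 (not isolated)
Conditions: mCPBA, CH2Cl2, reflux; wash; then MeOH, Et3N (cat.), rt
Reagents that add atoms: mCPBA, OOC(=O)c1cccc(Cl)c1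
Why: Baeyer–Villiger (Dakin-type) oxidation in which the ortho-methoxy group should favour aryl over hydride migration, and the labile aryl formate is then cleaved by methanolysis.

**Step 3**
Reactants: 4 3,5-dibromo-2-methoxyphenol; 5 methyl 4-chloroacetoacetate
Product: 6 methyl 4-(3,5-dibromo-2-methoxyphenoxy)-3-oxobutanoate
Conditions: NaH (2.2 equiv), THF/DMF, 0 °C to rt; aq. HCl work-up
Reagents that add atoms: none
Why: Williamson etherification in which the second equivalent of NaH holds the chloro keto ester as its C2 enolate, shielding the ketone while the phenoxide displaces the primary chloride at C4 by SN2.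

**Step 4**
Reactants: 6 methyl 4-(3,5-dibromo-2-methoxyphenoxy)-3-oxobutanoate; 7 methyl acrylate
Product: 9 methyl 3-(3,5-dibromo-2-methoxyphenoxy)-2,4-dioxocyclohexane-1-carboxylate, via Michael adduct 8 (not isolated)
Conditions: NaOMe (1.5 equiv), MeOH, 7 added slowly at 0 °C, then reflux; aq. HCl
Reagents that add atoms: none
Why: Methoxide deprotonates the doubly activated C2 methylene of 6 and conjugate addition to 7 forms C3'–C4', giving adduct 8. Proton exchange then makes the ketone enolate at the aryloxy-bearing carbon available, and this attacks the acrylate-derived ester in a 6-exo-trig Dieckmann-type closure that forms C1'–C6' with loss of methoxide; deprotonation of the acidic 1,3-dione pulls the equilibria forward. The closest known reaction type is the Michael–Claisen annulation of acetoacetates with acrylates to 4-carbalkoxycyclohexane-1,3-diones, as in the dimedone synthesis, and the aryloxy group makes the cyclising carbon more acidic than the methyl group of the parent case. No stereocentre has to be controlled, since the two methine carbons are enolisable and are erased by decarboxylation and aromatisation. The step needs Michael addition at C2 only, which the acidity difference secures, and a single acrylate uptake, which slow addition of one equivalent secures. Closure at the wrong carbon is excluded because every other enolate/ester pairing would give a four-membered ring.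

**Step 5**
Reactants: 9 methyl 3-(3,5-dibromo-2-methoxyphenoxy)-2,4-dioxocyclohexane-1-carboxylate
Product: 11 2-(3,5-dibromo-2-methoxyphenoxy)cyclohexane-1,3-dione, via dioxo acid 10 (not isolated)
Conditions: aq. NaOH, reflux; then HCl to pH 1, 80 °C
Reagents that add atoms: none
Why: Ester saponification followed by β-keto acid decarboxylation on acidification, the dione being protected from retro-Claisen cleavage as its enolate during the basic stage.

**Step 6**
Reactants: 11 2-(3,5-dibromo-2-methoxyphenoxy)cyclohexane-1,3-dione
Product: 12 3-bromo-2-(3,5-dibromo-2-methoxyphenoxy)cyclohex-2-en-1-one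
Conditions: Ph3PBr2, Et3N, CH2Cl2, 0 °C to rt
Reagents that add atoms: triphenylphosphine dibromide, BrP(Br)(c1ccccc1)(c1ccccc1)c1ccccc1
Why: Deoxybromination of a 1,3-dione through its enol oxyphosphonium salt and addition–elimination by bromide; because 11 is mirror-symmetric, only one bromoenone can form, and this fixes the C6' bromine.

**Step 7**
Reactants: 12 3-bromo-2-(3,5-dibromo-2-methoxyphenoxy)cyclohex-2-en-1-one
Product: 15 3,4,6-tribromo-2-(3,5-dibromo-2-methoxyphenoxy)phenol, via dibromoenone 13 (not isolated), via bromophenol 14 (not isolated)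
Conditions: Br2 (1.05 equiv), AcOH, rt to 70 °C; then Br2 (2.0 equiv), rt
Reagents that add atoms: bromine, BrBr
Why: Halogenative aromatisation of a cyclohexenone (bromination next to the carbonyl, loss of HBr, tautomerisation) should give phenol 14, whose hydroxyl then directs electrophilic bromination to its free ortho and para carbons C3' and C5', while ring A is deactivated by its two bromines.

**Step 8**
Reactants: 15 3,4,6-tribromo-2-(3,5-dibromo-2-methoxyphenoxy)phenol
Product: 16 3,4,6-tribromo-2-(3,5-dibromo-2-hydroxyphenoxy)phenol (target)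
Conditions: BBr3 (3 equiv), CH2Cl2, −78 °C to rt; then H2O
Reagents that add atoms: none
Why: Lewis acid cleavage of the aryl methyl ether by BBr3, which leaves the diaryl ether and the aryl bromides untouched.

**Compound list**
1 | 3,5-dibromo-2-hydroxybenzaldehyde | O=Cc1cc(Br)cc(Br)c1O | starting material
2 | 3,5-dibromo-2-methoxybenzaldehyde | COc1c(Br)cc(Br)cc1C=O | intermediate
3 | 3,5-dibromo-2-methoxyphenyl formate | COc1c(Br)cc(Br)cc1OC=O | intermediate
4 | 3,5-dibromo-2-methoxyphenol | COc1c(Br)cc(Br)cc1O | intermediate
5 | methyl 4-chloroacetoacetate (methyl 4-chloro-3-oxobutanoate) | COC(=O)CC(=O)CCl | starting material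
6 | methyl 4-(3,5-dibromo-2-methoxyphenoxy)-3-oxobutanoate | COC(=O)CC(=O)COc1cc(Br)cc(Br)c1OC | intermediate
7 | methyl acrylate | C=CC(=O)OC | starting material
8 | dimethyl 2-[(3,5-dibromo-2-methoxyphenoxy)acetyl]pentanedioate (racemic, labile centre) | COC(=O)CCC(C(=O)OC)C(=O)COc1cc(Br)cc(Br)c1OC | intermediate
9 | methyl 3-(3,5-dibromo-2-methoxyphenoxy)-2,4-dioxocyclohexane-1-carboxylate (keto form drawn; enolisable centres) | COC(=O)C1CCC(=O)C(Oc2cc(Br)cc(Br)c2OC)C1=O | intermediate
10 | 3-(3,5-dibromo-2-methoxyphenoxy)-2,4-dioxocyclohexane-1-carboxylic acid | OC(=O)C1CCC(=O)C(Oc2cc(Br)cc(Br)c2OC)C1=O | intermediate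
11 | 2-(3,5-dibromo-2-methoxyphenoxy)cyclohexane-1,3-dione | O=C1CCCC(=O)C1Oc1cc(Br)cc(Br)c1OC | intermediate
12 | 3-bromo-2-(3,5-dibromo-2-methoxyphenoxy)cyclohex-2-en-1-one | O=C1CCCC(Br)=C1Oc1cc(Br)cc(Br)c1OC | intermediate
13 | 3,6-dibromo-2-(3,5-dibromo-2-methoxyphenoxy)cyclohex-2-en-1-one (racemic) | O=C1C(Br)CCC(Br)=C1Oc1cc(Br)cc(Br)c1OC | intermediate
14 | 3-bromo-2-(3,5-dibromo-2-methoxyphenoxy)phenol | Oc1cccc(Br)c1Oc1cc(Br)cc(Br)c1OC | intermediate
15 | 3,4,6-tribromo-2-(3,5-dibromo-2-methoxyphenoxy)phenol | COc1c(Br)cc(Br)cc1Oc1c(O)c(Br)cc(Br)c1Br | intermediate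
16 | 3,4,6-tribromo-2-(3,5-dibromo-2-hydroxyphenoxy)phenol | Oc1c(Br)cc(Br)cc1Oc1c(O)c(Br)cc(Br)c1Br | target

**Step count:** 8 steps in total; longest linear sequence 8 steps (from 1).

**Steps most likely to fail**

Step 4 (key annulation). The base may be tied up as the unreactive C2 enolate of the open-chain adduct, so that ring closure is slow; a second acrylate may then add, or methoxide may cleave the β-keto ester. Fallback: the six-membered ring is taken preformed instead of being built. Commercial cyclohexane-1,3-dione undergoes diazo transfer (4-acetamidobenzenesulfonyl azide, Et3N, MeCN) to 2-diazocyclohexane-1,3-dione F1. O–H insertion of its carbenoid into phenol 4, catalysed by dirhodium tetraacetate Rh2(OAc)4 in benzene at reflux, should give the 2-aryloxy dione. This fallback sets out from 4 and comes back to the route at 11.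

Step 7 (aromatisation and bromination). Dehydrobromination may stall at the bromo ketone stage, or bromine may be consumed unselectively (ring A, or further ring B substitution) before aromatisation is complete. Fallback: dehydrogenation is separated from bromination and done by selenoxide elimination. Bromoenone 12 is deprotonated at the carbon next to the carbonyl (LiN(SiMe3)2, THF, −78 °C) and trapped with PhSeCl to give 3-bromo-2-(3,5-dibromo-2-methoxyphenoxy)-6-(phenylselanyl)cyclohex-2-en-1-one F2. Oxidation (H2O2, pyridine, CH2Cl2, 0 °C to rt) gives the selenoxide 3-bromo-2-(3,5-dibromo-2-methoxyphenoxy)-6-(phenylseleninyl)cyclohex-2-en-1-one F3, whose syn-elimination and tautomerisation should give phenol 14 as an isolated compound. Phenol 14 is then dibrominated with exactly two equivalents of Br2 in AcOH at rt. This fallback sets out from 12 and comes back to the route at 15.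

Step 3 (etherification). The hindered, electron-poor phenoxide may react slowly enough for the chloroacetoacetate enolate to self-condense or cyclise. Fallback: the keto ester is assembled by C-acylation instead of O-alkylation of a preformed acetoacetate. Phenol 4 is alkylated with methyl bromoacetate (K2CO3, acetone, reflux) to methyl 2-(3,5-dibromo-2-methoxyphenoxy)acetate F4, which is saponified (LiOH, THF/H2O) to 2-(3,5-dibromo-2-methoxyphenoxy)acetic acid F5. Activation with 1,1'-carbonyldiimidazole in THF gives the acyl imidazolide 2-(3,5-dibromo-2-methoxyphenoxy)-1-(imidazol-1-yl)ethanone F6. Masamune-type acylation of potassium methyl malonate (MgCl2, Et3N, MeCN) gives 2-[(3,5-dibromo-2-methoxyphenoxy)acetyl]-3-methoxy-3-oxopropanoic acid F7, which decarboxylates on acidic work-up. This fallback sets out from 4 and comes back to the route at 6.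

**Further compounds**
F1 | step 4 | 2-diazocyclohexane-1,3-dione | O=C1CCCC(=O)C1=[N+]=[N-]
F2 | step 7 | 3-bromo-2-(3,5-dibromo-2-methoxyphenoxy)-6-(phenylselanyl)cyclohex-2-en-1-one | O=C1C([Se]c2ccccc2)CCC(Br)=C1Oc1cc(Br)cc(Br)c1OC
F3 | step 7 | 3-bromo-2-(3,5-dibromo-2-methoxyphenoxy)-6-(phenylseleninyl)cyclohex-2-en-1-one | O=C1C([Se](=O)c2ccccc2)CCC(Br)=C1Oc1cc(Br)cc(Br)c1OC
F4 | step 3 | methyl 2-(3,5-dibromo-2-methoxyphenoxy)acetate | COC(=O)COc1cc(Br)cc(Br)c1OC
F5 | step 3 | 2-(3,5-dibromo-2-methoxyphenoxy)acetic acid | OC(=O)COc1cc(Br)cc(Br)c1OC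
F6 | step 3 | 2-(3,5-dibromo-2-methoxyphenoxy)-1-(imidazol-1-yl)ethanone | O=C(COc1cc(Br)cc(Br)c1OC)n1ccnc1
F7 | step 3 | 2-[(3,5-dibromo-2-methoxyphenoxy)acetyl]-3-methoxy-3-oxopropanoic acid | COC(=O)C(C(O)=O)C(=O)COc1cc(Br)cc(Br)c1OC
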